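The earlier runs and the new flask were computed from invented constants, noise included.

I decide to count half-lives of L rather than fit the steps one by one.

| setting | grey | flask |
|---|---|---|
| L | 0.78 M | 0.78 M |
| E | 0.97 M | 1.95 M |
| remark | run made earlier |  |
| time |  | 6.0 min |

grey run (percent of the L charged)

| time / min | D / % | Q / % | X / % | J / % | L / % | G / % |
|---|---|---|---|---|---|---|
| 1.33 | 1.7 | 0.8 | 2.8 | 14.2 | 82.7 | 2.7 |
| 2.50 | 0 | 2.8 | 4.1 | 17.8 | 68.5 | 6.0 |
| 4.00 | 0 | 5.5 | 9.7 | 17.7 | 59.8 | 8.3 |
| 5.00 | 0 | 6.3 | 14.8 | 17.3 | 52.3 | 8.0 |
| 6.00 | 1.3 | 10.6 | 17.9 | 16.7 | 46.2 | 8.4 |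
| 8.00 | 1.4 | 11.9 | 22.5 | 16.9 | 39.5 | 6.3 |

(each reading ± 1 percentage point)

- in percentages every species weighs as the L in it: one X counts as two
- steps under discussion: E + G -> D; E + J -> G; L + G -> X; G -> Q; L + E -> J

- where most of what was charged as L, at 6.0 min is found (L / J / X / D / G / Q)
- the largest share itself, whichever of these holds it, in percent of the L charged

In the grey run L reads 46.2% at 6.00 min, which, read as first-order decay from that one scattered reading, gives an apparent half-life h of 5.39 min. The bench rule is pseudo-first-order: take E as steady, let h go inversely with the E charged, and the flask gets h = 2.68 min. The border of that rule is the ratio of E to L charged, 2.50 in the flask and 1.24 in the grey run. Both stand below the 3 E per L that D takes, so E is the limiting reagent towards D, and the steady E of the rule is an assumption here. I therefore use h to compare runs, not as a constant.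

My count is n, the time of the flask divided by its h: 2.24, which puts L in the flask at an estimated 21.2%. The last grey reading lies at 1.49 half-lives, fewer than in the flask. There X already reads 22.5%, more than my L and more than Q at 11.9%. So I commit to X, above that reading.

The forecast also says X, at 29%: “X holds the largest share, though the rate constants are loosely fixed”.

The flask gives X at 27.7%, under these steps:

    E + G → D (k = 0.00110 M⁻¹ s⁻¹)
    E + J → G (k = 0.00800 M⁻¹ s⁻¹)
    L + G → X (k = 0.0100 M⁻¹ s⁻¹)
    G → Q (k = 0.00470 s⁻¹)
    L + E → J (k = 0.00270 M⁻¹ s⁻¹)

X leads Q, at 21.6%, by 6.1 percentage points, more than the 1.3 points between the forecast and the flask. L stands at 19.3%, where n counted 21.2%. For the neighbour flask charged with 1.2 M of E the rule gives h = 4.35 min, so its n is 1.38 and the count puts L at 38.5%; that flask holds 37.7%.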